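Substrate, dormant form and product with its crystals add up at every moment to the substrate charged, so we keep the books on one pool, S, of substrate plus dormant form.

substrate 2.3 M; gas phase 200 mM (held); time 50 h

    substrate ⇌ dormant form (K1 = 1.7, k1 = 0.00883 min⁻¹)
    crystals ⇌ product, rate k2*(cs2 - [product]) while solid is left; crystals form when [product] > cs2 (cs2 = 1.5 M, k2 = 0.0101 min⁻¹)
    gas phase ⇌ dissolved gas, rate k3*(csat - [dissolved gas]) (k3 = 0.00375 min⁻¹, csat = 200 mM)
    substrate + dissolved gas → product (k4 = 0.00410 L mol⁻¹ min⁻¹)

- what is said of product includes crystals
- crystals is a solid; its amount is given per volume of the solution
- at the start none of the gas is dissolved
- run time (flask): 50 h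

- Wednesday's: doubling the transfer coefficient of step 3, all else as stated
- Monday's: doubling the dissolution coefficient of step 2, all else as stated
- Friday's: doubling the solubility in step 2, all else as stated
- Thursday's: doubling the saturation concentration of gas phase, all else as stated

* the product and crystals together standing at 50 h, as a percentage of the substrate charged
* the change that raises the amount of product and crystals together at 50 h, in percent of the substrate charged most ("none" if none brings more than 2 percentage points) (Wednesday's / Monday's / Friday's / Thursday's / none)
* amount of product and crystals together at 50 h, in percent of the substrate charged, after Friday's

We begin by reckoning by hand. Substrate and dormant form exchange with a relaxation half-life of 0.824 h, far shorter than the run of 50 h, so we treat that exchange as balanced throughout. Balance puts 1.7 parts of dormant form beside each part of substrate. The pool therefore reacts through its free share f, substrate over substrate plus dormant form, which is one over one plus that constant: 0.370. With B for the dissolved gas, S falls in a pseudo-first-order way, with rate constant 0.00410 L mol⁻¹ min⁻¹ times f times B.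

Dissolved gas has a half-life of 1.2 h against the reaction at the charged concentrations, far shorter than the run, so we let its supply equal its use. Free substrate draws on it at a first-order rate u, which is 0.003493 min⁻¹ at the charge. Then B is the transfer coefficient times saturation, over the transfer coefficient plus u, which gives 0.104 M, a level approached from zero with a time constant of about 2.30 h. Holding that level gives a first conversion of 37.6 %, and the smaller u then lifts B to 0.126 M. The mean of the two levels, acting for the run less that time constant, gives 39.3 %. That is 0.905 M of product, below the solubility of 1.5 M, so no crystals form, and we expect Monday's and Friday's to change nothing. Thursday's doubles B, whereas Wednesday's multiplies it at the start by 1.32, less than double, so we choose Thursday's.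

The forecast gives 38.5 % (range 35 % to 41 %), 38.5 % after Friday's, and Thursday's as best. Its ground for that choice is: “Doubling the saturation concentration doubles the whole dissolved-gas level”.

The simulation gives 38.9 %, and 38.9 % after Friday's. Thursday's is best, gaining 26 percentage points against 8.8 points for Wednesday's and 0 points for Monday's. Crystals stand at 0 % at 50.0 h. The forecast held on all its answers.

In this flask at 50.0 h, substrate over substrate plus dormant form reads 0.362, beside f of 0.370. The neighbouring flask has the same charge, read at 30 h. The same steps give a first conversion of 24.7 %, a later gas level of 0.118 M, and then 24.3 % of product. Taking f of the remaining pool leaves 28.0 % as free substrate. That neighbouring flask stood at 24.1 % of product and 28 % of substrate.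

The rate constants are those of an exercise; the rest is arithmetic.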